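The vessel is closed, stirred and isothermal, and in it starting material and reagent meet a trace of free catalyst beside a capture agent. The flask asked about is the cedar run carried on to 20 h, and the maple run is the colder comparison.

| flask | starting material | second substrate | reagent | capture agent | free catalyst | temperature | remark | time |
|---|---|---|---|---|---|---|---|---|
| cedar | 10 mM | 10 mM | 20 mM | 0.50 mM | 14 µM | 5 °C | the very flask that is asked about, followed so far |  |
| maple | 10 mM | 10 mM | 20 mM | 0.25 mM | 14 µM | 0 °C | run made earlier |  |
| flask | 10 mM | 10.0 mM | 20.0 mM | 0.500 mM | 14 µM | 5 °C |  | 20 h |

| run | time / h | target / % | starting material / % |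
|---|---|---|---|
| cedar | 1.33 | 5.6 | 58.5 |
| cedar | 2.00 | 9.2 | 48.6 |
| cedar | 3.00 | 12.4 | 38.3 |
| cedar | 5.00 | 12.5 | 26.8 |
| cedar | 6.00 | 15.6 | 23.6 |
| cedar | 10.0 | 15.4 | 16.8 |
| cedar | 15.0 | 15.1 | 12.7 |
| maple | 0.417 | 0.6 | 89.7 |
| maple | 1.33 | 5.8 | 70.1 |
| maple | 2.50 | 10.0 | 55.2 |
| maple | 3.00 | 12.5 | 49.1 |
| maple | 5.00 | 14.9 | 35.6 |
| maple | 6.00 | 15.9 | 32.0 |
| maple | 8.00 | 20.7 | 25.4 |

(readings scatter by 1 percentage point)

- Tuesday's: at 20 h take out 90 % of the target then present, then wait 40 h
- Thursday's: at 20 h add free catalyst, 50.0 % of the amount charged, then wait 40 h
- Sunday's: at 20 h add reagent, 100 % of the amount charged, then wait 40 h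
- Monday's: change nothing and wait 40 h more
- Saturday's: at 20 h raise the temperature by 10 K, then wait 40 h

- target, in percent of the starting material first charged, at 20 h
- what to do for the largest gain in target; "none" if nothing gains more than 2 percentage points (Tuesday's / Thursday's / Sunday's / Monday's / Saturday's / none)
- target present, with what was taken out counted in, in percent of the starting material first charged, after Sunday's
- target present, with what was taken out counted in, in percent of the starting material first charged, after Saturday's

- target taken out counts as made
- additions bring no volume worth counting

Watch the target go flat while starting material keeps falling. In cedar the target reads 15.6 % at 6.00 h and 15.1 % at 15.0 h, while starting material drops from 23.6 % to 12.7 %. I read this as catalyst being lost, probably to the capture agent, which is charged at 35.7 times the catalyst. The last three cedar readings average 15.4 %, and on the charges that makes 110 for the turnover budget, the target made per catalyst charged before capture ends its work, which is its turnover number. Maple, colder and with half the capture agent, reads 20.7 % at 8.00 h, above the cedar level and rising. Those two settings changed together, so it is my assumption, not a reading, that the budget grows as capture agent shrinks, in inverse proportion.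

Now turn the settings by hand. From waiting, Monday's, I expect little, since the cedar line stands flat. Sunday's adds reagent, but the target level read above needs 1.54 mM of the 20.0 mM charged, so I do not take reagent for the limiting reagent, and I expect less than 2 percentage points. Saturday's heat cannot be read from these runs, since they change temperature and capture agent together, and I expect little from a flat line. The cedar readings show nothing for Tuesday's removal to work on, since the target stands flat there.

Thursday's brings new budget, worth 7.68 % of the starting material. Late in cedar the reciprocal of [starting material], taken as a fraction of the charge, climbs at about 0.384 h⁻¹, as a second-order loss does, and I extrapolate that to 10.2 % at 20 h. Scaling the early target rate of cedar to that [starting material] and to the added catalyst gives the catalyst 51.7 % of what is left. So I commit to about 15.4 % now and to Thursday's, gaining about 5.28 %, inside the new budget.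

The forecast gives 15.3 %, 15.5 % after Sunday's, 15.5 % after Saturday's and best none, holding that “Fresh catalyst would die quickly in excess capture agent”, and on that choice it differs from my reckoning.

The flask gives 16.1 %, and the best choice is Thursday's, gaining 5.1 points, against 0.92 points for Sunday's and 0.55 points for Saturday's, which end at 17.0 % and 16.7 %.

    2 starting material → homo dimer (k = 0.360 M⁻¹ min⁻¹, Ea = 70.0 kJ mol⁻¹)
    reagent + catalyst intermediate B → free catalyst + second product (k = 360 M⁻¹ min⁻¹, Ea = 44.0 kJ mol⁻¹)
    starting material + free catalyst ⇌ catalyst intermediate A (K = 1900 M⁻¹, k = 210 M⁻¹ min⁻¹, Ea = 39.0 kJ mol⁻¹, ΔH = −60.0 kJ mol⁻¹)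
    catalyst intermediate A + capture agent → trapped intermediate (k = 36.0 M⁻¹ min⁻¹, Ea = 45.0 kJ mol⁻¹)
    second substrate + free catalyst ⇌ catalyst intermediate B (K = 280 M⁻¹, k = 220 M⁻¹ min⁻¹, Ea = 38.0 kJ mol⁻¹, ΔH = −25.0 kJ mol⁻¹)
    reagent + catalyst intermediate A → free catalyst + target (k = 120 M⁻¹ min⁻¹, Ea = 42.0 kJ mol⁻¹)
    (constants at 5 °C)

Carry the budget to the neighbouring flask, charged with 0.12 mM of capture agent and otherwise the same. In the flask itself, at 20 h, 95.4 % of the catalyst stands as trapped intermediate and 3.47 % as free catalyst. Scaled inversely with capture agent, the budget of 110 comes for the neighbour to 64.0 % of the starting material, yet that flask holds 30.5 % of target. There the trapped intermediate is 50.6 % of the catalyst and free catalyst 41.2 %, while starting material is down to 4.23 % and homo dimer stands at 65.2 %.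

Readings and results stem from a simulated flask with constants of no real substance; scatter was added.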